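Numbering used below: intermediates up to 18 are octahydro-2H-chromenes (O1, C2, C3, C4, C4a, C5–C8, C8a). After ring enlargement they are 1-benzoxepines (O1, C2–C5, C5a, C6–C9, C9a), so C4a/C8a become C5a/C9a.

## Analysis of the target

The target is a C30 triterpenoid built from two 2,2,5a,7-tetramethyl-hexahydro-1-benzoxepine units. Oxepane ring A is fused to cyclohexene ring B, cyclohexene ring C to oxepane ring D, and a CH2–CH2 bridge joins the C6 alkene carbons of rings B and C. Each half has a trans fusion between a tertiary ether CH (C9a) and a methyl-bearing quaternary carbon (C5a). Both fusions are (5aS,9aS), so the halves are homochiral and the carbon skeleton is C2-symmetric. The symmetry is broken only at C3: ring A carries an (R)-carbinol, with the hydroxyl cis to the angular methyl group, and ring D carries a ketone. Five stereocentres therefore have to be set. Sensitive groups are the two tetrasubstituted alkenes next to quaternary carbons, the ring D ketone with one enolisable CH2, and the free secondary alcohol. The hard parts are the seven-membered ethers (closed onto a gem-dimethyl carbon and trans-fused next to a quaternary centre), the hindered alkenes, and giving two otherwise identical halves different oxidation levels. The strategy rests on C3 of rings A and D, which lies between O1–C2(CH3)2 and the C4H2–C5H2 unit: taking out C4 leaves a trans-fused 2,2-dimethyltetrahydropyran-3-one, a ring that closes in the six-membered manifold.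

## Retrosynthetic reasoning

**31 ⇒ 25 + 27.** After removal of the silyl ether (30), the bond between C6 of ring C and the bridge CH2 is cut. It is the one sp2–sp3 bond whose cleavage gives two halves of the same bicyclic skeleton. The ring D ketone stays in the electrophile 27, which needs no organometallic activation; the carbinol is masked in the nucleophile precursor 25. The forward step must couple a primary alkyl group to a tetrasubstituted enol triflate flanked by a quaternary carbon.

**25 ⇒ 21.** Functional-group changes only: iodide from alcohol 24, from benzyl ether 23; silyl ether from carbinol 22; carbinol from ketone 21 by reagent-controlled reduction. Both halves now trace back to ring A/D ketones (21 and 27) of one oxidation level.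

**21 ⇒ 18 and 27 ⇒ 15 (the key disconnection).** C4 is excised: the C3–C4 and C4–C5 bonds are cut and C3 is rejoined to C5, contracting the oxepanone to a pyranone. Cutting O1–C2 or O1–C9a instead would demand seven-membered ether closure at a tertiary or neopentylic carbon. The forward reaction has to insert one carbon from 19 on the CH2 side of the carbonyl only, and it creates no stereocentre.

**18 ⇒ 15 + 16.** The C5–CH2 bond of the side chain is cut; the two bridge carbons come from 16 through borane 17. This makes 15 the last common intermediate: one portion is homologated as the triflate (to 27), the other is coupled first so that ring A is enlarged on a substrate without a sulfonate ester.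

**15 ⇒ 11.** The enol triflate comes from a C5 ketone, the C6 methyl from enolate methylation (12, 13). Because C4a is quaternary, both enolisations can only go toward C6. The pyranone oxygen is carried as a silyl ether (13, 14) because a free pyranone would compete in enolate formation.

**11 ⇒ 6.** The O1–C2 bond is cut: the pyran is closed by 6-endo opening of epoxide 7 by the C8a hydroxyl at the tertiary carbon (8), followed by protecting-group exchange and oxidation (9, 10). The trans fusion requires that hydroxyl to be trans to the side chain on C4a.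

**6 ⇒ 4 + 5.** This is the stereochemical crux of the early part. Hydride reduction of a 2,2-disubstituted 1,3-dione places the new hydroxyl cis to the larger C2 substituent, which would give a cis-fused pyran. The carbinol of 4 is therefore used as a directing group: an Evans–Tishchenko reduction with 5 delivers hydride to the remaining ketone from the carbinol's own face. The new hydroxyl is then trans to the side chain, and the directing oxygen leaves the step as a benzoate, so the two oxygens are differentiated at once.

**4 ⇒ 3 ⇒ 1 + 2.** Enzymatic desymmetrisation of the prochiral dione 3 sets the quaternary centre; 3 comes from C-alkylation of 1 with 2.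

## Alternatives that were turned down

**Alternative 1: furanone [2+2] photocycloaddition, then cyclobutane opening.**
- Disconnection: a cyclobutane spanning C4, C5, C5a and C9a of ring D is imagined and cut at C5a–C9a and C4–C5, leading to the tethered furanone A1.
- Forward key step: irradiation of A1 gives the tricyclic adduct A2; reductive cleavage of the cyclobutane bond next to the ketone then enlarges the furanone to the oxepan-3-one.
- For: the quaternary centre, ring C and the C5a–C9a bond form in one C–C bond-forming step, and the ketone appears at the ring D oxidation level without a diazoalkane. On bond-forming economy it is stronger than the chosen route.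
- Against: with a four-atom tether, straight and crossed addition modes and hydrogen abstraction compete. Absolute control rests on one allylic silyloxy stereocentre acting through tether conformation. The adduct is cis-fused at the cyclobutane, and the C9a hydrogen is introduced only later by reduction and protonation of an α-oxy radical or anion, so the trans fusion is not secured. The C7 methyl and the enol triflate still have to be made.
- Comparison: the chosen route fixes the trans fusion through a chair transition state before the ring is enlarged, and the enlargement itself is stereochemically silent.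

**Alternative 2: double Birch reductive methylation of a chiral bibenzyl.**
- Disconnection: both C5a–CH3 bonds are cut, and rings B and C are traced to the arenes of bibenzyl A3.
- Forward key step: dissolving-metal reduction of A3 gives two amide enolates that are C-methylated to the bis-diene A4.
- For: both quaternary centres are set in one two-directional step under auxiliary control, and the bridge and both tetrasubstituted alkenes are present from the start. It avoids the two hindered cross-couplings of the chosen route and is stronger there.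
- Against: after the key step neither oxepane exists. The hindered amide carbon must become C5, two more carbons must be added, and a seven-membered ether must be closed at tertiary C2, which is the closure the ring enlargement avoids. The C9a carbinol must come from reducing a ketone next to the quaternary centre with the hydroxyl trans to the new chain, against the normal bias. Everything is done twice on a symmetric intermediate, so the final alcohol/ketone distinction is statistical.
- Comparison: the chosen route diverges deliberately from 15 into the two oxidation levels.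

**Alternative 3: transannular Prins closure of an eleven-membered cyclic acetal.**
- Disconnection: the C5a–C9a fusion bond is cut, opening rings A and B to the macrocyclic α-acetoxy ether A5.
- Forward key step: a Lewis acid ionises A5 to an oxocarbenium ion; the alkene carbon that becomes C5a attacks across the ring, and proton loss from C7 gives A6, which is identical with 23.
- For: rings A and B, the quaternary centre and the ring alkene form together, and the product is already at the level of 23 without ring enlargement, carbinol reduction or side-chain coupling. For the A/B half it is the shortest on paper.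
- Against: A5 is an eleven-membered ring containing a tetrasubstituted E-alkene and is itself a long synthesis. The fusion stereochemistry depends on macrocycle conformation, controlled only by the remote silyloxy centre. Proton loss can occur toward several positions. The ketone-bearing C/D half needs a separate solution.
- Comparison: the chosen route uses one sequence for both halves, and each stereo-determining step has a defined small-ring transition state.

Key step: step 13

Remark (assumption): baker's yeast is taken to reduce 3 in the sense known for 2-allyl-2-methylcyclohexane-1,3-diones, giving the (3S)-carbinol with hydroxyl and allylic chain cis; any C2 epimer is removed by chromatography of 4.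

## Route

Step 1
Reactants: 1 2-methylcyclohexane-1,3-dione; 2 1-bromo-3-methylbut-2-ene (prenyl bromide)
Product: 3 2-methyl-2-(3-methylbut-2-en-1-yl)cyclohexane-1,3-dione
Conditions: NaOH (1 M aq.), rt
Reagents that add atoms: prenyl bromide (2), CC(C)=CCBr
Why: C-alkylation of a cyclic 1,3-dione enolate with an allylic bromide; in water the enolate oxygens are hydrogen-bonded, which favours attack through carbon and gives the prochiral 2,2-disubstituted dione.

Step 2
Reactants: 3 2-methyl-2-(3-methylbut-2-en-1-yl)cyclohexane-1,3-dione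
Product: 4 (2S,3S)-3-hydroxy-2-methyl-2-(3-methylbut-2-en-1-yl)cyclohexan-1-one
Conditions: baker's yeast (Saccharomyces cerevisiae), sucrose, H2O, 30 °C
Reagents that add atoms: none
Why: Enzymatic desymmetrising reduction of one enantiotopic carbonyl; the yeast reductases should give the (3S)-carbinol with the hydroxyl cis to the prenyl chain, which also makes C2 a defined (S) quaternary centre.

Step 3
Reactants: 4 (2S,3S)-3-hydroxy-2-methyl-2-(3-methylbut-2-en-1-yl)cyclohexan-1-one; 5 benzaldehyde
Product: 6 (1S,2R,3S)-3-hydroxy-2-methyl-2-(3-methylbut-2-en-1-yl)cyclohexyl benzoate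
Conditions: PhCHO, SmI2 (cat.), THF, −10 °C
Reagents that add atoms: benzaldehyde (5), O=Cc1ccccc1
Why: Evans–Tishchenko reduction: the samarium-bound hemiacetal formed from the axial carbinol and 5 transfers hydride through a six-membered chelate to the ketone face syn to that oxygen, so the new hydroxyl is 1,3-anti to it and trans to the prenyl chain. The directing oxygen emerges as the benzoate, and the trans-1,3 arrangement on the ring blocks acyl migration.

Step 4
Reactants: 6 (1S,2R,3S)-3-hydroxy-2-methyl-2-(3-methylbut-2-en-1-yl)cyclohexyl benzoate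
Product: 8 (3S,4aR,5S,8aS)-3-hydroxy-2,2,4a-trimethyloctahydro-2H-chromen-5-yl benzoate, via epoxy alcohol 7 (not isolated)
Conditions: L-fructose-derived Shi ketone (ent-Shi ketone, cat.), KHSO5, K2CO3, MeCN/(MeO)2CH2/H2O, 0 °C; then CSA (cat.), CH2Cl2, 0 °C
Reagents that add atoms: potassium peroxymonosulfate (KHSO5), [K+].[O-]S(=O)(=O)OO
Why: Shi epoxidation sets the (S)-epoxide under reagent control, and acid-catalysed 6-endo opening by the trans-disposed hydroxyl at the tertiary carbon closes the pyran through a trans-decalin-like chair in which the epoxide C–O bond is equatorial. The 5-exo path would need a strained trans-fused oxabicyclo[4.3.0] transition state and attack at the less cation-stabilising carbon; the C3 carbinol configuration is carried over from the epoxide.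

Step 5
Reactants: 8 (3S,4aR,5S,8aS)-3-hydroxy-2,2,4a-trimethyloctahydro-2H-chromen-5-yl benzoate
Product: 9 (3S,4aR,5S,8aS)-3-[(tert-butyldimethylsilyl)oxy]-2,2,4a-trimethyloctahydro-2H-chromen-5-yl benzoate
Conditions: TBSOTf, 2,6-lutidine, CH2Cl2, 0 °C
Reagents that add atoms: tert-butyldimethylsilyl trifluoromethanesulfonate, CC(C)(C)[Si](C)(C)OS(=O)(=O)C(F)(F)F
Why: Silylation of a hindered equatorial secondary alcohol with a silyl triflate; the ether must survive hydride, oxidant and strong base in steps 6–9.

Step 6
Reactants: 9 (3S,4aR,5S,8aS)-3-[(tert-butyldimethylsilyl)oxy]-2,2,4a-trimethyloctahydro-2H-chromen-5-yl benzoate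
Product: 10 (3S,4aS,5S,8aS)-3-[(tert-butyldimethylsilyl)oxy]-2,2,4a-trimethyloctahydro-2H-chromen-5-ol
Conditions: i-Bu2AlH, CH2Cl2, −78 °C
Reagents that add atoms: none
Why: Reductive cleavage of the benzoate; the aluminium hydride attacks the ester carbonyl, which lies outside the hindered ring position, and leaves the silyl ether intact.

Step 7
Reactants: 10 (3S,4aS,5S,8aS)-3-[(tert-butyldimethylsilyl)oxy]-2,2,4a-trimethyloctahydro-2H-chromen-5-ol
Product: 11 (3S,4aR,8aS)-3-[(tert-butyldimethylsilyl)oxy]-2,2,4a-trimethyloctahydro-5H-chromen-5-one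
Conditions: Dess–Martin periodinane, CH2Cl2, rt
Reagents that add atoms: none
Why: Dess–Martin oxidation of a secondary alcohol; the neighbouring C4a is quaternary, so no stereocentre can epimerise.

Step 8
Reactants: 11 (3S,4aR,8aS)-3-[(tert-butyldimethylsilyl)oxy]-2,2,4a-trimethyloctahydro-5H-chromen-5-one
Product: 12 (3S,4aR,8aS)-3-[(tert-butyldimethylsilyl)oxy]-2,2,4a,6-tetramethyloctahydro-5H-chromen-5-one (mixture of C6 epimers)
Conditions: LiN(i-Pr)2, THF, −78 °C; MeI, −78 to −20 °C
Reagents that add atoms: iodomethane, CI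
Why: Enolate alkylation; the lithium enolate can form only toward C6 because C4a is quaternary, and the C6 configuration is irrelevant since the carbon becomes sp2 in step 9.

Step 9
Reactants: 12 (3S,4aR,8aS)-3-[(tert-butyldimethylsilyl)oxy]-2,2,4a,6-tetramethyloctahydro-5H-chromen-5-one
Product: 13 (3S,4aR,8aS)-3-[(tert-butyldimethylsilyl)oxy]-2,2,4a,6-tetramethyl-3,4,4a,7,8,8a-hexahydro-2H-chromen-5-yl trifluoromethanesulfonate
Conditions: KN(SiMe3)2, THF, −78 °C; PhNTf2, −78 to 0 °C
Reagents that add atoms: N-phenylbis(trifluoromethanesulfonimide), O=S(=O)(N(c1ccccc1)S(=O)(=O)C(F)(F)F)C(F)(F)F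
Why: O-sulfonylation of the only possible (tetrasubstituted) potassium enolate gives the enol triflate with the ring alkene in its final position between C5 and C6.

Step 10
Reactants: 13 (3S,4aR,8aS)-3-[(tert-butyldimethylsilyl)oxy]-2,2,4a,6-tetramethyl-3,4,4a,7,8,8a-hexahydro-2H-chromen-5-yl trifluoromethanesulfonate
Product: 14 (3S,4aR,8aS)-3-hydroxy-2,2,4a,6-tetramethyl-3,4,4a,7,8,8a-hexahydro-2H-chromen-5-yl trifluoromethanesulfonate
Conditions: HF·pyridine, THF, 0 °C to rt
Reagents that add atoms: none
Why: Fluoride-driven Si–O cleavage under mildly acidic conditions, to which the enol triflate is inert.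

Step 11
Reactants: 14 (3S,4aR,8aS)-3-hydroxy-2,2,4a,6-tetramethyl-3,4,4a,7,8,8a-hexahydro-2H-chromen-5-yl trifluoromethanesulfonate
Product: 15 (4aR,8aS)-2,2,4a,6-tetramethyl-3-oxo-3,4,4a,7,8,8a-hexahydro-2H-chromen-5-yl trifluoromethanesulfonate
Conditions: Dess–Martin periodinane, CH2Cl2, rt
Reagents that add atoms: none
Why: Dess–Martin oxidation to the α-alkoxy ketone under neutral conditions that do not touch the enol triflate; the C3 stereocentre, having served the cyclisation, disappears here.

Step 12
Reactants: 15 (4aR,8aS)-2,2,4a,6-tetramethyl-3-oxo-3,4,4a,7,8,8a-hexahydro-2H-chromen-5-yl trifluoromethanesulfonate; 16 benzyl vinyl ether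
Product: 18 (4aS,8aS)-5-[2-(benzyloxy)ethyl]-2,2,4a,6-tetramethyl-4a,7,8,8a-tetrahydro-2H-chromen-3(4H)-one, via 9-[2-(benzyloxy)ethyl]-9-BBN 17 (not isolated)
Conditions: 16, 9-BBN, THF, 0 °C to rt; then 15, Pd(dppf)Cl2 (cat.), AsPh3, K3PO4 (aq.), DMF, 50 °C
Reagents that add atoms: benzyl vinyl ether (16), C=COCc1ccccc1
Why: Hydroboration of the enol ether places boron on the terminal carbon, and B-alkyl Suzuki–Miyaura coupling (oxidative addition of zerovalent palladium to the C–OTf bond, base-assisted alkyl transfer from boron, reductive elimination) joins it to C5. The wide-bite-angle dppf ligand favours reductive elimination over β-elimination, and the ketone is tolerated because no B–H remains.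

Step 13
Reactants: 18 (4aS,8aS)-5-[2-(benzyloxy)ethyl]-2,2,4a,6-tetramethyl-4a,7,8,8a-tetrahydro-2H-chromen-3(4H)-one; 19 (trimethylsilyl)diazomethane
Product: 21 (5aS,9aS)-6-[2-(benzyloxy)ethyl]-2,2,5a,7-tetramethyl-4,5,5a,8,9,9a-hexahydro-1-benzoxepin-3(2H)-one, via C4-silyl ketone 20 (not isolated)
Conditions: 19, Me3Al, CH2Cl2, −78 to −20 °C; then HCl (1 M aq.), THF, rt
Reagents that add atoms: (trimethylsilyl)diazomethane (19), C[Si](C)(C)C=[N+]=[N-]
Why: Me3Al binds the C3 carbonyl oxygen and the diazo carbon of 19 adds to C3, giving a β-aluminoxy diazonium ion; the C3–C4 bond, which can lie antiperiplanar to the C–N2 bond, then shifts to the diazo carbon as N2 leaves, so both bonds to the inserted carbon are formed and the six-membered ether becomes the seven-membered ring A ketone 20. The closest known reaction type is the Lewis-acid-promoted homologation of cyclic ketones with 19, which has been applied to fused tetrahydropyran-3-ones to give oxepan-3-ones. No ring is closed by cyclisation: ring A arises by a 1,2-alkyl shift that enlarges an existing trans-fused ring, so no seven-membered closure has to be achieved. No stereocentre is created, and C4a and C8a of 18 reappear unchanged as C5a and C9a of 21. The one selectivity needed is migration of C4 and not C2: C2 bears the electron-withdrawing ring oxygen, which lowers its migratory aptitude, and it is fully substituted, which disfavours the conformer that would place it anti to the leaving group beside the bulky silyl group. The silyl group of 20 also shields the new ketone from a second insertion and is lost by protodesilylation in the acidic work-up. The tetrasubstituted alkene and the benzyl ether should not react with 19 or Me3Al at low temperature.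

Step 14
Reactants: 21 (5aS,9aS)-6-[2-(benzyloxy)ethyl]-2,2,5a,7-tetramethyl-4,5,5a,8,9,9a-hexahydro-1-benzoxepin-3(2H)-one
Product: 22 (3R,5aS,9aS)-6-[2-(benzyloxy)ethyl]-2,2,5a,7-tetramethyl-2,3,4,5,5a,8,9,9a-octahydro-1-benzoxepin-3-ol
Conditions: (S)-Me-CBS oxazaborolidine (cat.), BH3·SMe2, THF, −20 °C
Reagents that add atoms: none
Why: Corey–Bakshi–Shibata reduction; the catalyst–borane complex binds the carbonyl lone pair anti to the fully substituted C2 (large group) and delivers hydride to the face that gives the (R)-carbinol under reagent control.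

Step 15
Reactants: 22 (3R,5aS,9aS)-6-[2-(benzyloxy)ethyl]-2,2,5a,7-tetramethyl-2,3,4,5,5a,8,9,9a-octahydro-1-benzoxepin-3-ol
Product: 23 {(3R,5aS,9aS)-6-[2-(benzyloxy)ethyl]-2,2,5a,7-tetramethyl-2,3,4,5,5a,8,9,9a-octahydro-1-benzoxepin-3-yl}oxy(tert-butyl)dimethylsilane
Conditions: TBSOTf, 2,6-lutidine, CH2Cl2, 0 °C
Reagents that add atoms: tert-butyldimethylsilyl trifluoromethanesulfonate, CC(C)(C)[Si](C)(C)OS(=O)(=O)C(F)(F)F
Why: Silylation of the hindered carbinol so that it survives hydrogenolysis, iodination and the organolithium of step 19.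

Step 16
Reactants: 23 {(3R,5aS,9aS)-6-[2-(benzyloxy)ethyl]-2,2,5a,7-tetramethyl-2,3,4,5,5a,8,9,9a-octahydro-1-benzoxepin-3-yl}oxy(tert-butyl)dimethylsilane
Product: 24 2-{(3R,5aS,9aS)-3-[(tert-butyldimethylsilyl)oxy]-2,2,5a,7-tetramethyl-2,3,4,5,5a,8,9,9a-octahydro-1-benzoxepin-6-yl}ethan-1-ol
Conditions: H2 (1 atm), Pd/C, EtOAc, rt
Reagents that add atoms: none
Why: Hydrogenolysis of the benzyl ether; the tetrasubstituted alkene should resist heterogeneous hydrogenation at atmospheric pressure.

Step 17
Reactants: 24 2-{(3R,5aS,9aS)-3-[(tert-butyldimethylsilyl)oxy]-2,2,5a,7-tetramethyl-2,3,4,5,5a,8,9,9a-octahydro-1-benzoxepin-6-yl}ethan-1-ol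
Product: 25 tert-butyl{[(3R,5aS,9aS)-6-(2-iodoethyl)-2,2,5a,7-tetramethyl-2,3,4,5,5a,8,9,9a-octahydro-1-benzoxepin-3-yl]oxy}dimethylsilane
Conditions: I2, PPh3, imidazole, CH2Cl2, 0 °C to rt
Reagents that add atoms: iodine, II
Why: Appel-type iodination; iodide displaces the alkoxyphosphonium ion at the unhindered primary carbon by SN2.

Step 18
Reactants: 15 (4aR,8aS)-2,2,4a,6-tetramethyl-3-oxo-3,4,4a,7,8,8a-hexahydro-2H-chromen-5-yl trifluoromethanesulfonate; 19 (trimethylsilyl)diazomethane
Product: 27 (5aR,9aS)-2,2,5a,7-tetramethyl-3-oxo-2,3,4,5,5a,8,9,9a-octahydro-1-benzoxepin-6-yl trifluoromethanesulfonate, via C4-silyl ketone 26 (not isolated)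
Conditions: 19, Me3Al, CH2Cl2, −78 to −20 °C; then HCl (1 M aq.), THF, rt
Reagents that add atoms: (trimethylsilyl)diazomethane (19), C[Si](C)(C)C=[N+]=[N-]
Why: The same Lewis-acid-promoted diazoalkane homologation as in step 13, with the same preference for migration of the CH2 carbon; the enol triflate is inert to Me3Al at low temperature, and the product already has the ketone of ring D.

Step 19
Reactants: 25 tert-butyl{[(3R,5aS,9aS)-6-(2-iodoethyl)-2,2,5a,7-tetramethyl-2,3,4,5,5a,8,9,9a-octahydro-1-benzoxepin-3-yl]oxy}dimethylsilane; 27 (5aR,9aS)-2,2,5a,7-tetramethyl-3-oxo-2,3,4,5,5a,8,9,9a-octahydro-1-benzoxepin-6-yl trifluoromethanesulfonate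
Product: 30 tert-butyldimethylsilyl ether of the target (silyl ether at the ring A carbinol), via alkyllithium 28 (not isolated), via lithium borate 29 (not isolated)
Conditions: 25, t-BuLi, Et2O, −78 °C; B-methoxy-9-BBN, THF, −78 °C to rt; then 27, Pd(dppf)Cl2 (cat.), AsPh3, K3PO4 (aq.), DMF, rt
Reagents that add atoms: none
Why: Lithium–iodine exchange and capture by the borinate give a boron ate complex that transfers its primary alkyl group to palladium after oxidative addition of zerovalent palladium to the enol triflate (B-alkyl Suzuki–Miyaura coupling). The organolithium is consumed before 27 is added, and the borate does not add to the ketone.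

Step 20
Reactants: 30 tert-butyldimethylsilyl ether of the target
Product: 31 target
Conditions: HF·pyridine, THF, rt
Reagents that add atoms: none
Why: Fluoride-mediated cleavage of the silyl ether under mildly acidic conditions that should leave the ketone and both tetrasubstituted alkenes untouched.

## Compound list

1 | 2-methylcyclohexane-1,3-dione | CC1C(=O)CCCC1=O | starting material
2 | 1-bromo-3-methylbut-2-ene (prenyl bromide) | CC(C)=CCBr | starting material
3 | 2-methyl-2-(3-methylbut-2-en-1-yl)cyclohexane-1,3-dione | CC(C)=CCC1(C)C(=O)CCCC1=O | intermediate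
4 | (2S,3S)-3-hydroxy-2-methyl-2-(3-methylbut-2-en-1-yl)cyclohexan-1-one | CC(C)=CC[C@]1(C)C(=O)CCC[C@@H]1O | intermediate
5 | benzaldehyde | O=Cc1ccccc1 | starting material
6 | (1S,2R,3S)-3-hydroxy-2-methyl-2-(3-methylbut-2-en-1-yl)cyclohexyl benzoate | CC(C)=CC[C@]1(C)[C@@H](O)CCC[C@@H]1OC(=O)c1ccccc1 | intermediate
7 | (1S,2R,3S)-2-{[(2S)-3,3-dimethyloxiran-2-yl]methyl}-3-hydroxy-2-methylcyclohexyl benzoate | CC1(C)O[C@H]1C[C@]2(C)[C@@H](O)CCC[C@@H]2OC(=O)c3ccccc3 | intermediate
8 | (3S,4aR,5S,8aS)-3-hydroxy-2,2,4a-trimethyloctahydro-2H-chromen-5-yl benzoate | O=C(O[C@H]1CCC[C@@H]2OC(C)(C)[C@@H](O)C[C@@]12C)c1ccccc1 | intermediate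
9 | (3S,4aR,5S,8aS)-3-[(tert-butyldimethylsilyl)oxy]-2,2,4a-trimethyloctahydro-2H-chromen-5-yl benzoate | O=C(O[C@H]1CCC[C@@H]2OC(C)(C)[C@@H](O[Si](C)(C)C(C)(C)C)C[C@@]12C)c1ccccc1 | intermediate
10 | (3S,4aS,5S,8aS)-3-[(tert-butyldimethylsilyl)oxy]-2,2,4a-trimethyloctahydro-2H-chromen-5-ol | O[C@H]1CCC[C@@H]2OC(C)(C)[C@@H](O[Si](C)(C)C(C)(C)C)C[C@@]12C | intermediate
11 | (3S,4aR,8aS)-3-[(tert-butyldimethylsilyl)oxy]-2,2,4a-trimethyloctahydro-5H-chromen-5-one | O=C1CCC[C@@H]2OC(C)(C)[C@@H](O[Si](C)(C)C(C)(C)C)C[C@@]12C | intermediate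
12 | (3S,4aR,8aS)-3-[(tert-butyldimethylsilyl)oxy]-2,2,4a,6-tetramethyloctahydro-5H-chromen-5-one (C6 epimers) | O=C1C(C)CC[C@@H]2OC(C)(C)[C@@H](O[Si](C)(C)C(C)(C)C)C[C@@]12C | intermediate
13 | (3S,4aR,8aS)-3-[(tert-butyldimethylsilyl)oxy]-2,2,4a,6-tetramethyl-3,4,4a,7,8,8a-hexahydro-2H-chromen-5-yl trifluoromethanesulfonate | FC(F)(F)S(=O)(=O)OC1=C(C)CC[C@@H]2OC(C)(C)[C@@H](O[Si](C)(C)C(C)(C)C)C[C@@]12C | intermediate
14 | (3S,4aR,8aS)-3-hydroxy-2,2,4a,6-tetramethyl-3,4,4a,7,8,8a-hexahydro-2H-chromen-5-yl trifluoromethanesulfonate | FC(F)(F)S(=O)(=O)OC1=C(C)CC[C@@H]2OC(C)(C)[C@@H](O)C[C@@]12C | intermediate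
15 | (4aR,8aS)-2,2,4a,6-tetramethyl-3-oxo-3,4,4a,7,8,8a-hexahydro-2H-chromen-5-yl trifluoromethanesulfonate | FC(F)(F)S(=O)(=O)OC1=C(C)CC[C@@H]2OC(C)(C)C(=O)C[C@@]12C | intermediate
16 | benzyl vinyl ether | C=COCc1ccccc1 | starting material
17 | 9-[2-(benzyloxy)ethyl]-9-borabicyclo[3.3.1]nonane | c1ccccc1COCCB1C2CCCC1CCC2 | intermediate
18 | (4aS,8aS)-5-[2-(benzyloxy)ethyl]-2,2,4a,6-tetramethyl-4a,7,8,8a-tetrahydro-2H-chromen-3(4H)-one | c1ccccc1COCCC1=C(C)CC[C@@H]2OC(C)(C)C(=O)C[C@@]12C | intermediate
19 | (trimethylsilyl)diazomethane | C[Si](C)(C)C=[N+]=[N-] | starting material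
20 | (5aS,9aS)-6-[2-(benzyloxy)ethyl]-2,2,5a,7-tetramethyl-4-(trimethylsilyl)-4,5,5a,8,9,9a-hexahydro-1-benzoxepin-3(2H)-one (C4 epimers) | c1ccccc1COCCC1=C(C)CC[C@@H]2OC(C)(C)C(=O)C([Si](C)(C)C)C[C@@]12C | intermediate
21 | (5aS,9aS)-6-[2-(benzyloxy)ethyl]-2,2,5a,7-tetramethyl-4,5,5a,8,9,9a-hexahydro-1-benzoxepin-3(2H)-one | c1ccccc1COCCC1=C(C)CC[C@@H]2OC(C)(C)C(=O)CC[C@@]12C | intermediate
22 | (3R,5aS,9aS)-6-[2-(benzyloxy)ethyl]-2,2,5a,7-tetramethyl-2,3,4,5,5a,8,9,9a-octahydro-1-benzoxepin-3-ol | c1ccccc1COCCC1=C(C)CC[C@@H]2OC(C)(C)[C@H](O)CC[C@@]12C | intermediate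
23 | {(3R,5aS,9aS)-6-[2-(benzyloxy)ethyl]-2,2,5a,7-tetramethyl-2,3,4,5,5a,8,9,9a-octahydro-1-benzoxepin-3-yl}oxy(tert-butyl)dimethylsilane | c1ccccc1COCCC1=C(C)CC[C@@H]2OC(C)(C)[C@H](O[Si](C)(C)C(C)(C)C)CC[C@@]12C | intermediate
24 | 2-{(3R,5aS,9aS)-3-[(tert-butyldimethylsilyl)oxy]-2,2,5a,7-tetramethyl-2,3,4,5,5a,8,9,9a-octahydro-1-benzoxepin-6-yl}ethan-1-ol | OCCC1=C(C)CC[C@@H]2OC(C)(C)[C@H](O[Si](C)(C)C(C)(C)C)CC[C@@]12C | intermediate
25 | tert-butyl{[(3R,5aS,9aS)-6-(2-iodoethyl)-2,2,5a,7-tetramethyl-2,3,4,5,5a,8,9,9a-octahydro-1-benzoxepin-3-yl]oxy}dimethylsilane | ICCC1=C(C)CC[C@@H]2OC(C)(C)[C@H](O[Si](C)(C)C(C)(C)C)CC[C@@]12C | intermediate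
26 | (5aR,9aS)-2,2,5a,7-tetramethyl-3-oxo-4-(trimethylsilyl)-2,3,4,5,5a,8,9,9a-octahydro-1-benzoxepin-6-yl trifluoromethanesulfonate (C4 epimers) | FC(F)(F)S(=O)(=O)OC1=C(C)CC[C@@H]2OC(C)(C)C(=O)C([Si](C)(C)C)C[C@@]12C | intermediate
27 | (5aR,9aS)-2,2,5a,7-tetramethyl-3-oxo-2,3,4,5,5a,8,9,9a-octahydro-1-benzoxepin-6-yl trifluoromethanesulfonate | FC(F)(F)S(=O)(=O)OC1=C(C)CC[C@@H]2OC(C)(C)C(=O)CC[C@@]12C | intermediate
28 | {2-[(3R,5aS,9aS)-3-[(tert-butyldimethylsilyl)oxy]-2,2,5a,7-tetramethyl-2,3,4,5,5a,8,9,9a-octahydro-1-benzoxepin-6-yl]ethyl}lithium | [Li]CCC1=C(C)CC[C@@H]2OC(C)(C)[C@H](O[Si](C)(C)C(C)(C)C)CC[C@@]12C | intermediate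
29 | lithium B-methoxy-B-{2-[(3R,5aS,9aS)-3-[(tert-butyldimethylsilyl)oxy]-2,2,5a,7-tetramethyl-2,3,4,5,5a,8,9,9a-octahydro-1-benzoxepin-6-yl]ethyl}-9-borabicyclo[3.3.1]nonan-9-uide | [Li+].CO[B-]4(CCC1=C(C)CC[C@@H]2OC(C)(C)[C@H](O[Si](C)(C)C(C)(C)C)CC[C@@]12C)C5CCCC4CCC5 | intermediate
30 | tert-butyldimethylsilyl ether of the target | CC1=C(CCC2=C(C)CC[C@@H]3OC(C)(C)[C@H](O[Si](C)(C)C(C)(C)C)CC[C@@]23C)[C@]2(C)CCC(=O)C(C)(C)O[C@H]2CC1 | intermediate
31 | target | CC1=C(CCC2=C(C)CC[C@@H]3OC(C)(C)[C@H](O)CC[C@@]23C)[C@]2(C)CCC(=O)C(C)(C)O[C@H]2CC1 | target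

## Step count and least certain steps

Total step count: 20. Longest linear sequence: 19 steps (steps 1–17, 19 and 20); step 18 lies on the shorter branch from 15.

**Step 13 (key step).** Addition of the diazoalkane to a carbonyl flanked by a fully substituted carbon may be slow, so Lewis-acid decomposition of the reagent, methyl transfer from aluminium, epoxide formation or partial migration of C2 could erode the outcome. Fallback, from 18 back to 21: 18 can enolise only toward C4, so LiN(i-Pr)2 and Me3SiCl would give the silyl enol ether F1. Simmons–Smith cyclopropanation (Et2Zn, CH2I2) would give the siloxycyclopropane F2. Oxidative opening of the shared cyclopropane bond with FeCl3 in DMF would give the ring-enlarged β-chloro ketone F3, and NaOAc in MeOH the enone F4. Conjugate reduction with [(Ph3P)CuH]6 would then deliver 21. Here enolisation, not migratory aptitude, fixes the regiochemistry.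

**Step 3.** The samarium aldolate of 4 may fragment by retro-aldol ring opening, or hydride transfer within the bicyclic chelate may be slow; any C2 epimer in 4 would lead to the wrong ester. Fallback, from 3 back to 11:
- Reduction of 3 with Me-CBS oxazaborolidine of the appropriate hand and catecholborane should give the (2R,3R)-hydroxy ketone F5, with the hydroxyl again cis to the prenyl chain.
- Mitsunobu inversion (4-nitrobenzoic acid, PPh3, DIAD) would give the ester F6, and K2CO3 in MeOH the trans-hydroxy ketone F7.
- Epoxidation and acid treatment as in step 4 would lead through the epoxide F8 to the pyranol ketone F9, and TBSOTf would convert F9 into 11.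
- This line is shorter but hangs on an SN2 inversion at a neopentylic carbinol, which is why it is held in reserve.

**Step 4.** Competing 5-exo opening at the secondary epoxide carbon would give a tetrahydrofuran carbinol. Fallback, from 6 back to 8: cyclisation of 6 with Hg(OCOCF3)2 should follow Markovnikov control and give the 3-mercurio pyran F10. Oxidative demercuration (NaBH4, O2, DMF) would give 8 together with its C3 epimer F11. Dess–Martin oxidation of the mixture would give the single pyranone F12, and reduction with (R)-Me-CBS oxazaborolidine and BH3·SMe2 would return 8.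

**Step 12.** Oxidative addition and alkyl transfer at a tetrasubstituted triflate beside a quaternary carbon may be slow, so that loss of alkoxide from the β-alkoxyethyl group or hydrolysis of the triflate takes over. Fallback, from 15 back to 18: Stille coupling of 15 with Bu3SnCH=CH2 (Pd(PPh3)4, LiCl) would give the dienone F13. 9-BBN should hydroborate only the terminal vinyl group (borane F14), and NaBO3 would give the hydroxyethyl ketone F15. Benzylation with benzyl trichloroacetimidate and catalytic TfOH would give 18.

**Step 19.** Two hindered partners meet; slow alkyl transfer from boron may allow reduction or hydrolysis of the triflate and protodeboronation. Fallback, from 25 and 27 back to 30: zinc insertion into 25 (Zn, LiCl, THF) would give the alkylzinc iodide F16. Base-free Negishi coupling with 27 (Pd(OAc)2, SPhos) would give 30 without t-BuLi or a boron intermediate.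

**Step 14.** Reagent control may be opposed by the facial bias of the trans-fused oxepanone, giving poor selectivity at C3. Fallback, from 21 back to 22: NaBH4 reduction would give 22 together with its (3S)-epimer F17. The epimers would be separated by chromatography and F17 re-oxidised with Dess–Martin periodinane to 21 for recycling.

## Further compounds

F1 | step 13 | {(4aS,8aS)-5-[2-(benzyloxy)ethyl]-2,2,4a,6-tetramethyl-4a,7,8,8a-tetrahydro-2H-chromen-3-yl}oxy(trimethyl)silane | c1ccccc1COCCC1=C(C)CC[C@@H]2OC(C)(C)C(O[Si](C)(C)C)=C[C@@]12C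
F2 | step 13 | siloxycyclopropane from F1 (CH2 bridging C3 and C4, Me3SiO on C3) | c1ccccc1COCCC1=C(C)CC[C@@H]2OC(C)(C)C3(O[Si](C)(C)C)CC3[C@@]12C
F3 | step 13 | (5aS,9aS)-6-[2-(benzyloxy)ethyl]-5-chloro-2,2,5a,7-tetramethyl-4,5,5a,8,9,9a-hexahydro-1-benzoxepin-3(2H)-one | c1ccccc1COCCC1=C(C)CC[C@@H]2OC(C)(C)C(=O)CC(Cl)[C@@]12C
F4 | step 13 | (5aS,9aS)-6-[2-(benzyloxy)ethyl]-2,2,5a,7-tetramethyl-5a,8,9,9a-tetrahydro-1-benzoxepin-3(2H)-one | c1ccccc1COCCC1=C(C)CC[C@@H]2OC(C)(C)C(=O)C=C[C@@]12C
F5 | step 3 | (2R,3R)-3-hydroxy-2-methyl-2-(3-methylbut-2-en-1-yl)cyclohexan-1-one | CC(C)=CC[C@@]1(C)C(=O)CCC[C@H]1O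
F6 | step 3 | (1S,2R)-2-methyl-2-(3-methylbut-2-en-1-yl)-3-oxocyclohexyl 4-nitrobenzoate | CC(C)=CC[C@@]1(C)C(=O)CCC[C@@H]1OC(=O)c1ccc(cc1)[N+](=O)[O-]
F7 | step 3 | (2R,3S)-3-hydroxy-2-methyl-2-(3-methylbut-2-en-1-yl)cyclohexan-1-one | CC(C)=CC[C@@]1(C)C(=O)CCC[C@@H]1O
F8 | step 3 | (2R,3S)-2-{[(2S)-3,3-dimethyloxiran-2-yl]methyl}-3-hydroxy-2-methylcyclohexan-1-one | CC1(C)O[C@H]1C[C@@]2(C)C(=O)CCC[C@@H]2O
F9 | step 3 | (3S,4aR,8aS)-3-hydroxy-2,2,4a-trimethyloctahydro-5H-chromen-5-one | O=C1CCC[C@@H]2OC(C)(C)[C@@H](O)C[C@@]12C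
F10 | step 4 | (4aR,5S,8aS)-2,2,4a-trimethyl-3-[(trifluoroacetoxy)mercurio]octahydro-2H-chromen-5-yl benzoate | O=C(O[C@H]1CCC[C@@H]2OC(C)(C)C([Hg]OC(=O)C(F)(F)F)C[C@@]12C)c1ccccc1
F11 | step 4 | (3R,4aR,5S,8aS)-3-hydroxy-2,2,4a-trimethyloctahydro-2H-chromen-5-yl benzoate | O=C(O[C@H]1CCC[C@@H]2OC(C)(C)[C@H](O)C[C@@]12C)c1ccccc1
F12 | step 4 | (4aR,5S,8aS)-2,2,4a-trimethyl-3-oxooctahydro-2H-chromen-5-yl benzoate | O=C(O[C@H]1CCC[C@@H]2OC(C)(C)C(=O)C[C@@]12C)c1ccccc1
F13 | step 12 | (4aS,8aS)-5-ethenyl-2,2,4a,6-tetramethyl-4a,7,8,8a-tetrahydro-2H-chromen-3(4H)-one | C=CC1=C(C)CC[C@@H]2OC(C)(C)C(=O)C[C@@]12C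
F14 | step 12 | (4aS,8aS)-5-[2-(9-borabicyclo[3.3.1]nonan-9-yl)ethyl]-2,2,4a,6-tetramethyl-4a,7,8,8a-tetrahydro-2H-chromen-3(4H)-one | B3(CCC1=C(C)CC[C@@H]2OC(C)(C)C(=O)C[C@@]12C)C4CCCC3CCC4
F15 | step 12 | (4aS,8aS)-5-(2-hydroxyethyl)-2,2,4a,6-tetramethyl-4a,7,8,8a-tetrahydro-2H-chromen-3(4H)-one | OCCC1=C(C)CC[C@@H]2OC(C)(C)C(=O)C[C@@]12C
F16 | step 19 | {2-[(3R,5aS,9aS)-3-[(tert-butyldimethylsilyl)oxy]-2,2,5a,7-tetramethyl-2,3,4,5,5a,8,9,9a-octahydro-1-benzoxepin-6-yl]ethyl}zinc iodide | I[Zn]CCC1=C(C)CC[C@@H]2OC(C)(C)[C@H](O[Si](C)(C)C(C)(C)C)CC[C@@]12C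
F17 | step 14 | (3S,5aS,9aS)-6-[2-(benzyloxy)ethyl]-2,2,5a,7-tetramethyl-2,3,4,5,5a,8,9,9a-octahydro-1-benzoxepin-3-ol | c1ccccc1COCCC1=C(C)CC[C@@H]2OC(C)(C)[C@@H](O)CC[C@@]12C
A1 | alternative 1 | 5-[(4S)-4-[(tert-butyldimethylsilyl)oxy]-5-methylhex-5-en-1-yl]-2,2-dimethylfuran-3(2H)-one | CC(C)(C)[Si](C)(C)O[C@H](C(C)=C)CCCC1=CC(=O)C(C)(C)O1
A2 | alternative 1 | tricyclic furanone–cyclobutane–cyclohexane photoadduct | CC(C)(C)[Si](C)(C)O[C@H]1CCC[C@@]23OC(C)(C)C(=O)[C@@H]2C[C@@]13C
A3 | alternative 2 | 1,2-bis{3-methoxy-2-[2-(methoxymethyl)pyrrolidine-1-carbonyl]-6-methylphenyl}ethane (both auxiliaries of the one hand that sets the quaternary centres of A4 as drawn; the structures of A3 and A4 do not show that hand) | Cc1ccc(OC)c(C(=O)N2CCCC2COC)c1CCc1c(C)ccc(OC)c1C(=O)N1CCCC1COC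
A4 | alternative 2 | bis(1-methyl-2-methoxycyclohexa-2,5-diene) bis-amide with both quaternary centres | CC1=C(CCC2=C(C)CC=C(OC)[C@@]2(C)C(=O)N2CCCC2COC)[C@](C)(C(=O)N2CCCC2COC)C(OC)=CC1
A5 | alternative 3 | eleven-membered cyclic α-acetoxy ether with E ring alkene (acetal and C7 configurations immaterial) | CC(=O)OC1CCC(C)/C(CCOCc2ccccc2)=C(C)/CC[C@@H](O[Si](C)(C)C(C)(C)C)C(C)(C)O1
A6 | alternative 3 | ring A/B bicycle with silylated carbinol and benzyloxyethyl side chain (identical with 23) | c1ccccc1COCCC1=C(C)CC[C@@H]2OC(C)(C)[C@H](O[Si](C)(C)C(C)(C)C)CC[C@@]12C
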